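## Structural features

The target is a (2S)-flavanone: the resorcinol-type ring A is fused to the dihydropyranone ring C (O1, C2, C3, C4=O), and the catechol ring B is attached by a single bond at C2. Ring A carries hydroxyls on C5 and C7 with a prenyl group on C6 between them; ring B carries hydroxyls on C4' and C5' and a prenyl group on C3'. C2 is the only stereocentre and has no stereogenic neighbour, so the problem is absolute control, not relative control. Each prenyl group has an ortho hydroxyl that adds across the trisubstituted alkene under acid to give a 2,2-dimethylchroman. The C2–O1 bond is β to the C4 carbonyl and para to the 4'-OH, so base opens ring C to the chalcone, which racemises C2 and can re-close through O5, moving the side chain from C6 to C8. The real difficulties are therefore telling O1 from O5 so that the ring A chain ends on C6, securing one configuration at C2, and ordering events so that finished prenyl groups never meet acid or base. The key step uses the fact that each prenyl group is an aryl–CH2–CH= unit (on C6 of ring A and C3' of ring B) capped by C(CH3)2, so robust allyl groups can stand in until the last step.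

## Logic of the disconnections

**19 to 17 and 18.** The two CH=C(CH3)2 double bonds, one in the C6 chain and one in the C3' chain, are cut. This removes every acid-sensitive ortho-hydroxy prenyl unit from all earlier steps and reduces both chains to terminal allyl groups. The forward step must run on four free phenols, including a catechol, without isomerising allyl to propenyl and without touching C2. 17 is kept fully unprotected on purpose: any protected variant would put an acid step after the prenyl groups exist.

**17 to 16.** Four aryl O–CH2OCH3 bonds are cut. These acetals tolerate organolithium, hydroxide, light and transfer hydrogenation, and all four leave in one acid step that terminal allyl groups survive. The demand is that the acid does not open ring C.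

**16 to 15.** No skeletal bond is cut; the configuration at C2 is separated from the construction of the skeleton, 16 being one enantiomer of 15. The reason is that ring closure by oxa-Michael addition is reversible, and an invertive closure at a benzylic carbinol bearing a para-alkoxy ring risks ionisation and elimination. The gain is a robust racemic assembly. The demand is a catalyst that distinguishes the enantiomers of the ketone; the cost is at most half of the material.

**15 to 14.** The O1–C2 bond is cut. 14 has a single free phenol, para to the ring A allyl group, so closure can only place that allyl on C6. The demand is a mild base and acceptance of an equilibrium.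

**14 to 9 and 13.** The Cα=Cβ bond is cut, dividing the molecule into two halves of similar size. The demand is a hydroxide-stable protecting-group set on both halves.

**13 to 12, 11, then 10 and 4.** Two O–CH2 acetal bonds are cut to reach 12. The aryl–CH2 bond of 12 is traced through a [3,3] shift to the O–allyl bond of 11, which comes from 10 and 4. The position is fixed because only one ortho carbon of the allylated oxygen bears hydrogen. The demand is selective alkylation of the more acidic hydroxyl of 10.

**9 to 8, then 6 through 7.** The aryl–C(=O) bond is cut and the acetyl group returned to the oxygen para to the allyl group. This makes the precursor symmetric, so both ortho positions are equivalent and the free hydroxyl of 9 is necessarily the one para to the allyl group. The demand is a neutral acyl shift: a Lewis acid would strip the acetals and erase the difference between the oxygens. 8 arises from 6 by exchange of silicon for acetyl through 7.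

**6 to 5 and 4, then 3.** The aryl–CH2 bond between the two acetal-bearing carbons is cut. The flanking acetals direct a lithium base to exactly this carbon, so the allyl group enters para to the silyl ether. The demand is that the silyl ether neither directs nor migrates.

**3 to 2 to 1.** Two O–CH2 bonds and one O–Si bond are cut. The one silylated oxygen is the future O1; marking it at the start is what later distinguishes C6 from C8. The demand is a mono-functionalisation of a threefold-symmetric triol, which is statistical.

## Other disconnections considered

Alternative 1: The cut runs through ring C at C2–C3 and O1–C8a (flavanone numbering). A chiral Lewis acid would join aldehyde A2 and the methyl-substituted silyloxy diene A3 in a hetero-Diels–Alder reaction to give dihydropyranone A1 with C2 set by the catalyst.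
- In its favour: the stereocentre is created catalytically and in one sense, with no loss of half the material. On this point the alternative is better than the chosen plan, which resolves 15. It is the equal of the chosen plan in relying on a Claisen-derived ring B aldehyde.
- Against it here: A1 contains only ring C. Ring A must still be grown from the C6 methyl group by acylation and a base-mediated aromatising closure, during which the C2–O1 bond, β to the carbonyl, can open by E1cB and lose the configuration just won. The ring A side chain has to be placed in an open-chain polycarbonyl intermediate. Because A2 already carries a prenyl group, that alkene must pass through the acidic elimination that completes the cycloaddition and through the final acetal cleavage.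
- Comparison: mechanistically the step is most likely a stepwise Mukaiyama aldol and cyclisation, which does not harm it. In step count the work after its key step would exceed what the chosen plan needs after its own ring closure.

Alternative 2: The cut is at the two aryl–CH2 bonds, on C6 and on C3', each traced through a [3,3] shift to a tertiary allyl ether on O5 and on O4'. Heating bis-ether A5 would give A4.
- In its favour: both prenyl groups form in one metal-free step with complete atom economy. On this point it is better than the metathesis, which needs a ruthenium catalyst and expels a volatile alkene. The regiochemistry on ring A is as secure as in the chosen plan, since C6 is the only free ortho position of O5; on this point the two are equal.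
- Against it here: A5 needs two tertiary aryl ethers, one on the chelated and hindered O5. Such ethers are normally made indirectly and ionise easily. The shift is run on a compound that already holds the C2 configuration, and it liberates the 5-OH and 4'-OH, the groups that help ring C to open on heating. Above all, A4 still carries two acetals, so the last step would be an acid treatment of a compound with two ortho-hydroxy prenyl groups, which is the exposure the chosen plan is built to avoid.
- Comparison: the step counts are comparable.

Alternative 3: The cut is at C4a–C5 inside ring A. An alkoxide base would turn the triketo ester A7 into a dienolate whose C4a attacks the ester carbon, closing ring A, which enolises to the arene A6.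
- In its favour: the route is biomimetic, and the substitution pattern of ring A, including the chain on C6, follows from the open chain. There is no C6/C8 question and no statistical desymmetrisation of a symmetric triol; on this point it is better than step 1 of the chosen plan.
- Against it here: A7 is a sensitive poly-β-carbonyl compound that is long to assemble and has competing modes of closure. The base acts on a dihydropyranone whose C2–O1 bond is β to a carbonyl, so ring opening and loss of configuration compete with the desired closure. Both prenyl groups are already present, and A6 still needs an acid step to free ring B.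
- Comparison: the step count would be clearly higher than in the chosen plan.

Key step: step 13

Remark on the chemistry: decoding the SMILES strings of 19 and 17 confirms a (2S)-flavanone with side chains on C6 and C3' in both, so no structure needed correction. The acetal-protected flavanones are assumed to be configurationally stable in neutral and weakly acidic media.

## Route

Step 1
Reactants: 1 phloroglucinol (benzene-1,3,5-triol)
Product: 2 5-(triisopropylsilyloxy)benzene-1,3-diol
Conditions: TIPSCl (1.0 equiv), imidazole, DMF, 0 °C → rt
Reagents that add atoms: triisopropylsilyl chloride, CC(C)[Si](Cl)(C(C)C)C(C)C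
Why: Statistical mono-silylation of a threefold-symmetric triol; the bulky chloride used in one equivalent holds back bis-silylation and unreacted 1 is removed with water. The silylated oxygen is the future O1 of ring C.

Step 2
Reactants: 2 5-(triisopropylsilyloxy)benzene-1,3-diol
Product: 3 [3,5-bis(methoxymethoxy)phenoxy]triisopropylsilane
Conditions: MOMCl, iPr2NEt, CH2Cl2, 0 °C → rt
Reagents that add atoms: chloromethyl methyl ether, COCCl
Why: O-alkylation of both free phenols to methoxymethyl acetals, which later direct the metalation and leave under mild acid at the end.

Step 3
Reactants: 3 [3,5-bis(methoxymethoxy)phenoxy]triisopropylsilane; 4 allyl bromide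
Product: 6 [4-allyl-3,5-bis(methoxymethoxy)phenoxy]triisopropylsilane, via aryllithium 5 (not isolated)
Conditions: n-BuLi, THF, 0 °C; CuI (10 mol%), 4, −78 °C → rt
Reagents that add atoms: none
Why: Directed ortho-metalation: the carbon between the two acetal oxygens is the most acidic and doubly chelated site, and the bulky silyl ether does not direct, so the allyl group enters para to the silyl ether. The copper-catalysed allylation of the aryllithium gives the same product by either SN2 or SN2' attack.

Step 4
Reactants: 6 [4-allyl-3,5-bis(methoxymethoxy)phenoxy]triisopropylsilane
Product: 8 4-allyl-3,5-bis(methoxymethoxy)phenyl acetate, via tetrabutylammonium phenoxide 7 (not isolated)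
Conditions: TBAF, THF, 0 °C; then Ac2O, rt
Reagents that add atoms: acetic anhydride, CC(=O)OC(C)=O
Why: Fluoride cleaves the aryl O–Si bond and the phenoxide so formed is acetylated in the same flask (desilylation, then O-acylation).

Step 5
Reactants: 8 4-allyl-3,5-bis(methoxymethoxy)phenyl acetate
Product: 9 1-[3-allyl-6-hydroxy-2,4-bis(methoxymethoxy)phenyl]ethan-1-one
Conditions: hν (254 nm, quartz), degassed cyclohexane, 20 °C
Reagents that add atoms: none
Why: Photo-Fries rearrangement: homolysis of the aryl O–acyl bond, in-cage recombination at an ortho carbon and tautomerisation. Both ortho positions are equivalent and the para position is blocked, so only the ketone with its hydroxyl para to the allyl group can form; the neutral conditions keep both acetals, which a Lewis-acid Fries shift would remove.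

Step 6
Reactants: 10 3,4-dihydroxybenzaldehyde; 4 allyl bromide
Product: 11 4-(allyloxy)-3-hydroxybenzaldehyde
Conditions: NaHCO3, NaI (cat.), DMF, 40 °C
Reagents that add atoms: none
Why: Williamson ether synthesis; the 4-OH, para to the formyl group, is the more acidic hydroxyl, so the weak base ionises and alkylates it selectively.

Step 7
Reactants: 11 4-(allyloxy)-3-hydroxybenzaldehyde
Product: 12 3-allyl-4,5-dihydroxybenzaldehyde
Conditions: PhNEt2, 190 °C, under argon
Reagents that add atoms: none
Why: Aromatic Claisen rearrangement; of the two ortho carbons of the allylated oxygen only one bears hydrogen, so the [3,3] shift and rearomatisation place the allyl group there.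

Step 8
Reactants: 12 3-allyl-4,5-dihydroxybenzaldehyde
Product: 13 3-allyl-4,5-bis(methoxymethoxy)benzaldehyde
Conditions: MOMCl, iPr2NEt, CH2Cl2, 0 → 40 °C
Reagents that add atoms: chloromethyl methyl ether, COCCl
Why: O-alkylation of both catechol hydroxyls to acetals that withstand the hydroxide of the next step.

Step 9
Reactants: 9 1-[3-allyl-6-hydroxy-2,4-bis(methoxymethoxy)phenyl]ethan-1-one; 13 3-allyl-4,5-bis(methoxymethoxy)benzaldehyde
Product: 14 (E)-1-[3-allyl-6-hydroxy-2,4-bis(methoxymethoxy)phenyl]-3-[3-allyl-4,5-bis(methoxymethoxy)phenyl]prop-2-en-1-one
Conditions: KOH, EtOH/H2O, 0 °C → rt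
Reagents that add atoms: none
Why: Claisen–Schmidt condensation of the methyl ketone with the non-enolisable aldehyde; E1cB dehydration gives the (E)-enone. Acetals and terminal alkenes are inert to aqueous-ethanolic hydroxide at room temperature.

Step 10
Reactants: 14 (E)-1-[3-allyl-6-hydroxy-2,4-bis(methoxymethoxy)phenyl]-3-[3-allyl-4,5-bis(methoxymethoxy)phenyl]prop-2-en-1-one
Product: 15 rac-6-allyl-2-[3-allyl-4,5-bis(methoxymethoxy)phenyl]-5,7-bis(methoxymethoxy)chroman-4-one
Conditions: NaOAc, EtOH, reflux
Reagents that add atoms: none
Why: Intramolecular oxa-Michael addition (6-endo-trig) of the only free phenol, which lies para to the ring A allyl group and so fixes that group on C6 and not C8. C2 is formed without control, as the racemate.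

Step 11
Reactants: 15 rac-6-allyl-2-[3-allyl-4,5-bis(methoxymethoxy)phenyl]-5,7-bis(methoxymethoxy)chroman-4-one
Product: 16 (2S)-6-allyl-2-[3-allyl-4,5-bis(methoxymethoxy)phenyl]-5,7-bis(methoxymethoxy)chroman-4-one
Conditions: RuCl(p-cymene)[(R,R)-TsDPEN] (2 mol%), HCO2H/Et3N 5:2, EtOAc, 25 °C, stopped just past half conversion
Reagents that add atoms: none
Why: Kinetic resolution by Noyori-type asymmetric transfer hydrogenation. The (R,R) catalyst delivers hydride to give a 4R carbinol, which is the matched cis reduction of the 2R enantiomer, so the 2S ketone is expected to remain (at most half of the material) and is separated from the flavan-4-ol by chromatography. The formic acid medium contains no free base and cannot open ring C.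

Step 12
Reactants: 16 (2S)-6-allyl-2-[3-allyl-4,5-bis(methoxymethoxy)phenyl]-5,7-bis(methoxymethoxy)chroman-4-one
Product: 17 (2S)-6-allyl-2-(3-allyl-4,5-dihydroxyphenyl)-5,7-dihydroxychroman-4-one
Conditions: HCl (3 M) in MeOH, 45 °C, under argon
Reagents that add atoms: none
Why: Acid-catalysed acetal exchange removes all four methoxymethyl groups. Terminal allyl groups, unlike prenyl groups, do not cyclise onto a neighbouring phenol under these conditions, and C2 should hold its configuration in the absence of base.

Step 13
Reactants: 17 (2S)-6-allyl-2-(3-allyl-4,5-dihydroxyphenyl)-5,7-dihydroxychroman-4-one; 18 2-methyl-2-butene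
Product: 19 (2S)-2-[3,4-dihydroxy-5-(3-methylbut-2-en-1-yl)phenyl]-5,7-dihydroxy-6-(3-methylbut-2-en-1-yl)chroman-4-one (CNP0117506.1)
Conditions: second-generation Grubbs catalyst (H2IMes)(PCy3)Cl2Ru=CHPh (10 mol%), 18/CH2Cl2 1:1, 40 °C, degassed, sealed vessel
Reagents that add atoms: none
Why: Olefin cross-metathesis by the Chauvin mechanism: the large excess of 18 converts the benzylidene into Ru=C(CH3)2 and Ru=CHCH3 carbenes, and [2+2] addition of Ru=C(CH3)2 to each ArCH2CH=CH2 unit gives a ruthenacyclobutane that collapses to ArCH2CH=C(CH3)2 and Ru=CH2, which 18 turns back into a substituted carbene with loss of propene. Any crotyl arene formed through the ethylidene carbene is still a reactive disubstituted alkene and is carried on to the prenyl stage, whereas the trisubstituted product alkenes are too hindered to re-enter, so the system converges on 19. The closest known reaction type is the cross-metathesis of allylarenes and ortho-allylphenols with 2-methyl-2-butene under this catalyst. No ring closes: the two allyl groups sit on different rings far apart, and the excess of 18 outcompetes homodimerisation, which is reversible in any case. No stereocentre is formed, and C2 is untouched because the medium is neutral and aprotic. The selectivities needed are reaction at the two terminal alkenes only, which holds because the carbene ignores the ketone and the four phenols, and suppression of allyl-to-propenyl isomerisation, which is secured by the mild temperature, a short reaction time and 18 as co-solvent. Because this is the last step, neither ortho-hydroxy prenyl group ever meets acid or base.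

## Compound list

1 | phloroglucinol (benzene-1,3,5-triol) | Oc1cc(O)cc(O)c1 | starting material
2 | 5-(triisopropylsilyloxy)benzene-1,3-diol | CC(C)[Si](Oc1cc(O)cc(O)c1)(C(C)C)C(C)C | intermediate
3 | [3,5-bis(methoxymethoxy)phenoxy]triisopropylsilane | COCOc1cc(OCOC)cc(O[Si](C(C)C)(C(C)C)C(C)C)c1 | intermediate
4 | allyl bromide (3-bromoprop-1-ene) | C=CCBr | starting material
5 | [2,6-bis(methoxymethoxy)-4-(triisopropylsilyloxy)phenyl]lithium | [Li]c1c(OCOC)cc(O[Si](C(C)C)(C(C)C)C(C)C)cc1OCOC | intermediate (not isolated)
6 | [4-allyl-3,5-bis(methoxymethoxy)phenoxy]triisopropylsilane | C=CCc1c(OCOC)cc(O[Si](C(C)C)(C(C)C)C(C)C)cc1OCOC | intermediate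
7 | tetrabutylammonium 4-allyl-3,5-bis(methoxymethoxy)phenoxide | C=CCc1c(OCOC)cc([O-])cc1OCOC.CCCC[N+](CCCC)(CCCC)CCCC | intermediate (not isolated)
8 | 4-allyl-3,5-bis(methoxymethoxy)phenyl acetate | C=CCc1c(OCOC)cc(OC(C)=O)cc1OCOC | intermediate
9 | 1-[3-allyl-6-hydroxy-2,4-bis(methoxymethoxy)phenyl]ethan-1-one | CC(=O)c1c(O)cc(OCOC)c(CC=C)c1OCOC | intermediate
10 | 3,4-dihydroxybenzaldehyde | O=Cc1ccc(O)c(O)c1 | starting material
11 | 4-(allyloxy)-3-hydroxybenzaldehyde | C=CCOc1ccc(C=O)cc1O | intermediate
12 | 3-allyl-4,5-dihydroxybenzaldehyde | C=CCc1cc(C=O)cc(O)c1O | intermediate
13 | 3-allyl-4,5-bis(methoxymethoxy)benzaldehyde | C=CCc1cc(C=O)cc(OCOC)c1OCOC | intermediate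
14 | (E)-1-[3-allyl-6-hydroxy-2,4-bis(methoxymethoxy)phenyl]-3-[3-allyl-4,5-bis(methoxymethoxy)phenyl]prop-2-en-1-one | C=CCc1cc(/C=C/C(=O)c2c(O)cc(OCOC)c(CC=C)c2OCOC)cc(OCOC)c1OCOC | intermediate
15 | rac-6-allyl-2-[3-allyl-4,5-bis(methoxymethoxy)phenyl]-5,7-bis(methoxymethoxy)chroman-4-one (racemate, C2 undefined) | C=CCc1cc(C2CC(=O)c3c(cc(OCOC)c(CC=C)c3OCOC)O2)cc(OCOC)c1OCOC | intermediate
16 | (2S)-6-allyl-2-[3-allyl-4,5-bis(methoxymethoxy)phenyl]-5,7-bis(methoxymethoxy)chroman-4-one | C=CCc1cc([C@@H]2CC(=O)c3c(cc(OCOC)c(CC=C)c3OCOC)O2)cc(OCOC)c1OCOC | intermediate
17 | (2S)-6-allyl-2-(3-allyl-4,5-dihydroxyphenyl)-5,7-dihydroxychroman-4-one | C=CCc1cc([C@@H]2CC(=O)c3c(cc(O)c(CC=C)c3O)O2)cc(O)c1O | intermediate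
18 | 2-methyl-2-butene | CC=C(C)C | starting material
19 | (2S)-2-[3,4-dihydroxy-5-(3-methylbut-2-en-1-yl)phenyl]-5,7-dihydroxy-6-(3-methylbut-2-en-1-yl)chroman-4-one (CNP0117506.1) | CC(C)=CCc1cc([C@@H]2CC(=O)c3c(cc(O)c(CC=C(C)C)c3O)O2)cc(O)c1O | target

## Step count and least certain steps

Total: 13 steps. Longest linear sequence: 10 steps (steps 1–5, then 9–13); the ring B aldehyde takes 3 steps (6–8) and joins at step 9.

**Step 13 (key step).** The most likely failure is migration of the terminal double bonds into conjugation with the arenes, caused by ruthenium hydride species that form as the catalyst decays; slow turnover from binding of the catechol to ruthenium would make this worse. Fallback: set out from 16 and run the same cross-metathesis with 18 on the fully protected compound, where no phenol is free, to give (2S)-2-[3,4-bis(methoxymethoxy)-5-(3-methylbut-2-en-1-yl)phenyl]-5,7-bis(methoxymethoxy)-6-(3-methylbut-2-en-1-yl)chroman-4-one F1. Then cleave the acetals with dilute HCl in MeOH at room temperature, stopping as soon as conversion is complete, to come back at 19. The price is one brief acid contact of the prenyl groups.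

**Step 5.** Escape of the radical pair from the solvent cage (giving the free phenol) and screening of the light by the strongly absorbing product may limit conversion; the allyl group may also undergo photoreactions. Fallback: set out from 6, remove the silyl group with TBAF to give 4-allyl-3,5-bis(methoxymethoxy)phenol F2, brominate ortho to the hydroxyl with NBS (1 equiv, CH2Cl2, −78 °C) to give 4-allyl-2-bromo-3,5-bis(methoxymethoxy)phenol F3, then treat with n-BuLi (2.2 equiv, THF, −78 °C) for deprotonation and bromine–lithium exchange and acylate the dianion with N-methoxy-N-methylacetamide, coming back at 9.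

**Step 11.** The rate difference between the enantiomers may be too small, because the acetal on O5 and the flanking substituents hinder the carbonyl and slow hydride transfer; the sense of the resolution also rests on a model. Fallback: set out from 15 and separate the enantiomers by preparative chromatography on a polysaccharide chiral stationary phase, coming back at 16. This makes no new compound (F0).

**Step 12.** Acid-mediated opening and re-closure of ring C may erode the configuration once the 4'-OH is free, or the catechol acetals may cleave incompletely under conditions mild enough to avoid this. Fallback: set out from 15, cleave the acetals on the racemate to give rac-6-allyl-2-(3-allyl-4,5-dihydroxyphenyl)-5,7-dihydroxychroman-4-one F4, and only then separate the enantiomers by chiral chromatography, coming back at 17. The configuration is then fixed after the acid step instead of before it.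

**Step 7.** Thermal degradation or air oxidation of the free hydroxy aldehyde and of the catechol formed at 190 °C may lower the throughput. Fallback: set out from 11, protect the free hydroxyl first (MOMCl, iPr2NEt) to give 4-(allyloxy)-3-(methoxymethoxy)benzaldehyde F5, run the Claisen rearrangement on this ether to give 3-allyl-4-hydroxy-5-(methoxymethoxy)benzaldehyde F6, and protect the liberated hydroxyl (MOMCl, iPr2NEt), coming back at 13.

## Further compounds

F1 | step 13 | (2S)-2-[3,4-bis(methoxymethoxy)-5-(3-methylbut-2-en-1-yl)phenyl]-5,7-bis(methoxymethoxy)-6-(3-methylbut-2-en-1-yl)chroman-4-one | CC(C)=CCc1cc([C@@H]2CC(=O)c3c(cc(OCOC)c(CC=C(C)C)c3OCOC)O2)cc(OCOC)c1OCOC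
F2 | step 5 | 4-allyl-3,5-bis(methoxymethoxy)phenol | C=CCc1c(OCOC)cc(O)cc1OCOC
F3 | step 5 | 4-allyl-2-bromo-3,5-bis(methoxymethoxy)phenol | C=CCc1c(OCOC)cc(O)c(Br)c1OCOC
F0 | step 11 | none | none
F4 | step 12 | rac-6-allyl-2-(3-allyl-4,5-dihydroxyphenyl)-5,7-dihydroxychroman-4-one (racemate, C2 undefined) | C=CCc1cc(C2CC(=O)c3c(cc(O)c(CC=C)c3O)O2)cc(O)c1O
F5 | step 7 | 4-(allyloxy)-3-(methoxymethoxy)benzaldehyde | C=CCOc1ccc(C=O)cc1OCOC
F6 | step 7 | 3-allyl-4-hydroxy-5-(methoxymethoxy)benzaldehyde | C=CCc1cc(C=O)cc(OCOC)c1O
A1 | alternative 1 | (2S)-2-[3,4-bis(methoxymethoxy)-5-(3-methylbut-2-en-1-yl)phenyl]-6-methyl-2,3-dihydro-4H-pyran-4-one | CC(C)=CCc1cc([C@@H]2CC(=O)C=C(C)O2)cc(OCOC)c1OCOC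
A2 | alternative 1 | 3,4-bis(methoxymethoxy)-5-(3-methylbut-2-en-1-yl)benzaldehyde | CC(C)=CCc1cc(C=O)cc(OCOC)c1OCOC
A3 | alternative 1 | (E)-4-methoxy-2-(trimethylsilyloxy)penta-1,3-diene | C=C(O[Si](C)(C)C)/C=C(\C)OC
A4 | alternative 2 | (2S)-5-hydroxy-2-[4-hydroxy-3-(methoxymethoxy)-5-(3-methylbut-2-en-1-yl)phenyl]-7-(methoxymethoxy)-6-(3-methylbut-2-en-1-yl)chroman-4-one | CC(C)=CCc1cc([C@@H]2CC(=O)c3c(cc(OCOC)c(CC=C(C)C)c3O)O2)cc(OCOC)c1O
A5 | alternative 2 | (2S)-7-(methoxymethoxy)-2-[3-(methoxymethoxy)-4-(2-methylbut-3-en-2-yloxy)phenyl]-5-(2-methylbut-3-en-2-yloxy)chroman-4-one | C=CC(C)(C)Oc1ccc([C@@H]2CC(=O)c3c(cc(OCOC)cc3OC(C)(C)C=C)O2)cc1OCOC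
A6 | alternative 3 | (2S)-2-[3,4-bis(methoxymethoxy)-5-(3-methylbut-2-en-1-yl)phenyl]-5,7-dihydroxy-6-(3-methylbut-2-en-1-yl)chroman-4-one | CC(C)=CCc1cc([C@@H]2CC(=O)c3c(cc(O)c(CC=C(C)C)c3O)O2)cc(OCOC)c1OCOC
A7 | alternative 3 | methyl 2-(3-methylbut-2-en-1-yl)-3-oxo-4-{(2S)-2-[3,4-bis(methoxymethoxy)-5-(3-methylbut-2-en-1-yl)phenyl]-4-oxo-3,4-dihydro-2H-pyran-6-yl}butanoate (ester α-carbon undefined) | COC(=O)C(CC=C(C)C)C(=O)CC1=CC(=O)C[C@@H](c2cc(CC=C(C)C)c(OCOC)c(OCOC)c2)O1
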